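## Retrosynthetic overview

1. Target ⇐ removal of four MOM ethers from the (3S) tetra-MOM ketone. C3–H ⇐ enantioselective protonation of a chiral palladium enolate made from the allyl enol carbonate of the racemic ketone.
2. Racemic ketone ⇐ C3–C1' bond by palladium-catalysed α-arylation of 5,7-bis(methoxymethoxy)chroman-4-one with the fully elaborated ring B bromide.
3. Chromanone core ⇐ rings A and C made together in one operation from a monocyclic pyrone triketide (Claisen closure gives ring A, amine loss and oxa-Michael addition close ring C). Pyrone ⇐ triacetic acid lactone + methyl 3-(dimethylamino)propanoate.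
4. Ring B bromide ⇐ 4-bromoresorcinol (MOM-directed lithiation between the two oxygens) + (E)-allylic bromide ⇐ geranyl acetate (terminal-selective hydration).
5. Ring order: ring B is bought; rings A and C are formed together in the key step; no other ring is formed.

Assumption: the target SMILES corresponds to 3S, and the enantiomer of the PHOX ligand that delivers 3S in step 9 is established by the first run.

## Route

Step 1
Reactants: 1 geranyl acetate
Product: 4 (2E)-3,7-dimethyloct-2-ene-1,7-diol, via organomercurial 2 (not isolated), via hydroxy acetate 3 (not isolated)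
Conditions: Hg(OAc)2, THF/H2O (1:1), 0 °C to rt; then NaBH4, 3 M NaOH, 0 °C; then MeOH, rt
Reagents that add atoms: water, O
Why: Oxymercuration–demercuration (Markovnikov hydration) takes place only at the electron-richer 6,7-alkene because the 2,3-alkene is deactivated by the allylic acetate, and the basic work-up saponifies the acetate, so the E-alkene is untouched.

Step 2
Reactants: 4 (2E)-3,7-dimethyloct-2-ene-1,7-diol
Product: 5 (6E)-8-bromo-2,6-dimethyloct-6-en-2-ol
Conditions: CBr4, PPh3, CH2Cl2, −20 to 0 °C
Reagents that add atoms: carbon tetrabromide, BrC(Br)(Br)Br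
Why: Appel bromination converts only the primary allylic alcohol (SN2 on the alkoxyphosphonium ion), the tertiary alcohol being unable to react this way at low temperature, and the E geometry is kept.

Step 3
Reactants: 6 4-bromoresorcinol
Product: 7 1-bromo-2,4-bis(methoxymethoxy)benzene
Conditions: NaH, DMF, 0 °C; MOMCl, 0 °C to rt
Reagents that add atoms: chloromethyl methyl ether (MOMCl), COCCl
Why: Williamson-type O-alkylation of both phenoxides gives the acetal ethers that protect the phenols and direct the next lithiation.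

Step 4
Reactants: 7 1-bromo-2,4-bis(methoxymethoxy)benzene; 5 (6E)-8-bromo-2,6-dimethyloct-6-en-2-ol
Product: 9 (6E)-8-[3-bromo-2,6-bis(methoxymethoxy)phenyl]-2,6-dimethyloct-6-en-2-ol, via aryllithium 8 (not isolated)
Conditions: LiN(i-Pr)2 (2.2 equiv), 7 (2.2 equiv), THF, −78 °C; CuI (10 mol %); 5 (1 equiv), −78 to −20 °C; H2O
Reagents that add atoms: none
Why: Directed ortho-metalation by the amide base removes the proton flanked by the two OMOM groups without bromine–lithium exchange, and copper-catalysed SN2 allylation then places the chain between the oxygens with the E-alkene retained (one aryllithium equivalent is spent on the tertiary OH and returns 7 on quench).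

Step 5
Reactants: 10 triacetic acid lactone (4-hydroxy-6-methyl-2H-pyran-2-one); 11 methyl 3-(dimethylamino)propanoate
Product: 13 6-[4-(dimethylamino)-2-oxobutyl]-4-hydroxy-2H-pyran-2-one, via dilithio dianion 12 (not isolated)
Conditions: LiN(i-Pr)2 (4.2 equiv), 10 (2 equiv), THF, −78 to 0 °C; 11 (1 equiv), −78 °C to rt; aq HCl to pH 6, reverse-phase filtration
Reagents that add atoms: none
Why: Claisen-type C-acylation of the O,C-dianion of the pyrone at its terminal carbanion by the ester builds the triketide chain, and the dimethylamino group is too poor a leaving group to eliminate under these conditions.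

Step 6 (key step: rings A and C in one operation)
Reactants: 13 6-[4-(dimethylamino)-2-oxobutyl]-4-hydroxy-2H-pyran-2-one
Product: 17 5,7-dihydroxychroman-4-one, via triketo ester 14 (not isolated), via Mannich ketone 15 (not isolated), via aryl vinyl ketone 16 (not isolated)
Conditions: Mg(OMe)2 (6 equiv), MeOH, reflux, 16 h; then AcOH to pH 6, 65 °C, 2 h
Reagents that add atoms: none
Why: Proposed new method: methoxide opens the pyrone to the magnesium-chelated 3,5,7-triketo ester 14, whose C6 methylene attacks the ester carbon in a biomimetic Claisen cyclisation (closest known reaction type: Mg(OMe)2-mediated conversion of 6-(2-oxoalkyl)-4-hydroxy-2-pyrones into acylphloroglucinols and of the styryl analogue into a flavanone) to build ring A as 15, and on buffering the Mannich base loses dimethylamine to vinyl ketone 16, which closes ring C by 6-endo oxa-Michael addition of the ortho phenol (the Mannich-base route to chroman-4-ones), with no stereocentre formed.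

Step 7
Reactants: 17 5,7-dihydroxychroman-4-one
Product: 18 5,7-bis(methoxymethoxy)chroman-4-one
Conditions: NaH (2.3 equiv), DMF, 0 °C; MOMCl, 0 °C to rt
Reagents that add atoms: chloromethyl methyl ether (MOMCl), COCCl
Why: O-alkylation of both phenoxides (including the chelated 5-OH once deprotonated) masks the acidic protons before the enolate chemistry.

Step 8
Reactants: 18 5,7-bis(methoxymethoxy)chroman-4-one; 9 (6E)-8-[3-bromo-2,6-bis(methoxymethoxy)phenyl]-2,6-dimethyloct-6-en-2-ol
Product: 19 racemic 3-{3-[(2E)-7-hydroxy-3,7-dimethyloct-2-en-1-yl]-2,4-bis(methoxymethoxy)phenyl}-5,7-bis(methoxymethoxy)chroman-4-one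
Conditions: Pd2(dba)3 (2.5 mol %), t-Bu3P·HBF4 (6 mol %), NaOt-Bu (3.3 equiv), toluene, 70 °C; pH 7 buffer
Reagents that add atoms: none
Why: Palladium-catalysed ketone enolate α-arylation (Buchwald–Hartwig type) joins the only enolisable position of 18 to the aryl bromide after oxidative addition at zerovalent palladium, the ortho substituent blocks a second arylation, and C3 is formed racemic here because it is set in step 9.

Step 9
Reactants: 19 racemic tetra-MOM isoflavanone
Product: 21 (3S)-3-{3-[(2E)-7-hydroxy-3,7-dimethyloct-2-en-1-yl]-2,4-bis(methoxymethoxy)phenyl}-5,7-bis(methoxymethoxy)chroman-4-one, via bis(allyl carbonate) 20 (not isolated)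
Conditions: KN(SiMe3)2 (2.1 equiv), THF, −78 °C; allyl chloroformate (2.2 equiv), −78 to 0 °C; then Meldrum's acid (3.5 equiv), Pd2(dba)3 (2.5 mol %), (CF3)3-t-BuPHOX (6.5 mol %, enantiomer as required for 3S), THF, 25 to 40 °C
Reagents that add atoms: none
Why: Proposed new method: O-acylation of the potassium enolate (and of the tertiary alkoxide) gives allyl enol carbonate 20, which zerovalent palladium ionises with loss of CO2 to the same PHOX-bound palladium enolate that is formed in the decarboxylative asymmetric protonation of allyl 3-aryl-4-oxochroman-3-carboxylates (closest known reaction type), and its face-selective C-protonation by Meldrum's acid, steered by the ortho-OMOM aryl group, sets 3S while the acidic, base-free medium prevents re-enolisation.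

Step 10
Reactants: 21 (3S) tetra-MOM isoflavanone
Product: 22 (3S)-3-{2,4-dihydroxy-3-[(2E)-7-hydroxy-3,7-dimethyloct-2-en-1-yl]phenyl}-5,7-dihydroxy-2,3-dihydro-4H-chromen-4-one
Conditions: ZnBr2 (6 equiv), n-PrSH (12 equiv), CH2Cl2, 0 °C, 15 min; pH 6 phosphate buffer
Reagents that add atoms: none
Why: Lewis-acid-assisted acetal cleavage, in which ZnBr2 activates each aryl MOM ether and the thiol captures the methoxymethyl cation, is fast and nearly neutral at 0 °C, so the trisubstituted alkene, the tertiary alcohol and the enolisable C3–H (3S) are left untouched.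

## Compound list

1 | geranyl acetate | CC(C)=CCC/C(C)=C/COC(C)=O | starting material
2 | (2E)-6-(acetoxymercurio)-7-hydroxy-3,7-dimethyloct-2-en-1-yl acetate | CC(=O)OC/C=C(\C)CCC([Hg]OC(C)=O)C(C)(C)O | intermediate (not isolated)
3 | (2E)-7-hydroxy-3,7-dimethyloct-2-en-1-yl acetate | CC(=O)OC/C=C(\C)CCCC(C)(C)O | intermediate (not isolated)
4 | (2E)-3,7-dimethyloct-2-ene-1,7-diol | OC/C=C(\C)CCCC(C)(C)O | intermediate
5 | (6E)-8-bromo-2,6-dimethyloct-6-en-2-ol | BrC/C=C(\C)CCCC(C)(C)O | intermediate
6 | 4-bromoresorcinol | Oc1ccc(Br)c(O)c1 | starting material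
7 | 1-bromo-2,4-bis(methoxymethoxy)benzene | COCOc1ccc(Br)c(OCOC)c1 | intermediate
8 | 3-bromo-2,6-bis(methoxymethoxy)phenyllithium | [Li]c1c(OCOC)ccc(Br)c1OCOC | intermediate (not isolated)
9 | (6E)-8-[3-bromo-2,6-bis(methoxymethoxy)phenyl]-2,6-dimethyloct-6-en-2-ol | C/C(=C\Cc1c(OCOC)ccc(Br)c1OCOC)CCCC(C)(C)O | intermediate
10 | triacetic acid lactone (4-hydroxy-6-methyl-2H-pyran-2-one) | Cc1cc(O)cc(=O)o1 | starting material
11 | methyl 3-(dimethylamino)propanoate | COC(=O)CCN(C)C | starting material
12 | dilithium 6-methylene-6H-pyran-2,4-bis(olate) (dianion of 10) | [Li+].[Li+].C=C1C=C([O-])C=C([O-])O1 | intermediate (not isolated)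
13 | 6-[4-(dimethylamino)-2-oxobutyl]-4-hydroxy-2H-pyran-2-one | CN(C)CCC(=O)Cc1cc(O)cc(=O)o1 | intermediate
14 | methyl 9-(dimethylamino)-3,5,7-trioxononanoate (as magnesium chelate) | COC(=O)CC(=O)CC(=O)CC(=O)CCN(C)C | intermediate (not isolated)
15 | 3-(dimethylamino)-1-(2,4,6-trihydroxyphenyl)propan-1-one | CN(C)CCC(=O)c1c(O)cc(O)cc1O | intermediate (not isolated)
16 | 1-(2,4,6-trihydroxyphenyl)prop-2-en-1-one | C=CC(=O)c1c(O)cc(O)cc1O | intermediate (not isolated)
17 | 5,7-dihydroxychroman-4-one | O=C1CCOc2cc(O)cc(O)c12 | intermediate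
18 | 5,7-bis(methoxymethoxy)chroman-4-one | COCOc1cc(OCOC)c2C(=O)CCOc2c1 | intermediate
19 | racemic 3-{3-[(2E)-7-hydroxy-3,7-dimethyloct-2-en-1-yl]-2,4-bis(methoxymethoxy)phenyl}-5,7-bis(methoxymethoxy)chroman-4-one | C/C(=C\Cc1c(OCOC)ccc(C2COc3cc(OCOC)cc(OCOC)c3C2=O)c1OCOC)CCCC(C)(C)O | intermediate
20 | allyl 3-{3-[(2E)-7-(allyloxycarbonyloxy)-3,7-dimethyloct-2-en-1-yl]-2,4-bis(methoxymethoxy)phenyl}-5,7-bis(methoxymethoxy)-2H-chromen-4-yl carbonate | C=CCOC(=O)OC1=C(c2ccc(OCOC)c(C/C=C(\C)CCCC(C)(C)OC(=O)OCC=C)c2OCOC)COc2cc(OCOC)cc(OCOC)c12 | intermediate (not isolated)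
21 | (3S)-3-{3-[(2E)-7-hydroxy-3,7-dimethyloct-2-en-1-yl]-2,4-bis(methoxymethoxy)phenyl}-5,7-bis(methoxymethoxy)chroman-4-one | C/C(=C\Cc1c(OCOC)ccc([C@H]2COc3cc(OCOC)cc(OCOC)c3C2=O)c1OCOC)CCCC(C)(C)O | intermediate
22 | (3S)-3-{2,4-dihydroxy-3-[(2E)-7-hydroxy-3,7-dimethyloct-2-en-1-yl]phenyl}-5,7-dihydroxy-2,3-dihydro-4H-chromen-4-one | C/C(=C\Cc1c(O)ccc([C@H]2COc3cc(O)cc(O)c3C2=O)c1O)CCCC(C)(C)O | target

## Step count and risks

Total step count: 10. Longest linear sequence: 6 steps (1 → 2 → 4 → 8 → 9 → 10; the core branch 5 → 6 → 7 → 8 → 9 → 10 is equally long).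

Three steps most likely to fail:

Step 6. The triketo ester may close in the aldol sense (a resorcylic ester) instead of the Claisen sense, or the amine may be lost too slowly for ring C to close. The fallback sets out from 10: its dianion 12 is acylated instead with ethyl 3-(trimethylsilyl)propiolate to give 4-hydroxy-6-[2-oxo-4-(trimethylsilyl)but-3-yn-1-yl]-2H-pyran-2-one F1. Mg(OMe)2 in MeOH then removes the silyl group, closes ring A by the same Claisen mode and closes ring C by 6-endo-dig oxa-Michael addition of the new phenoxide to the ynone, so no elimination is needed and both rings still form together, giving 5,7-dihydroxy-4H-chromen-4-one F2. Hydrogenation of its C2=C3 bond (H2, Pd/C, EtOAc) brings the route back at 17.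

Step 9. The one-pot enol carbonate formation and palladium-enolate protonation may give low enantiomeric excess with this hindered, 5-oxygenated substrate. The fallback sets out from 19 and uses dynamic kinetic resolution by asymmetric transfer hydrogenation: RuCl[(S,S)-TsDPEN](p-cymene) (or its mirror image, whichever gives the 3S series) with HCO2H/Et3N racemises the ketone faster than it is reduced and funnels it to cis-(3S,4S)-3-{3-[(2E)-7-hydroxy-3,7-dimethyloct-2-en-1-yl]-2,4-bis(methoxymethoxy)phenyl}-5,7-bis(methoxymethoxy)chroman-4-ol F3, in which C3 can no longer enolise. Oxidation of the benzylic alcohol with Dess–Martin periodinane buffered with NaHCO3 (CH2Cl2, 0 °C) brings the route back at 21.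

Step 10. The final deprotection may erode the labile C3 centre or cyclise the side chain onto a freed phenol. The fallback sets out from 19 and puts the stereocentre-setting step last: the four MOM groups are removed at the racemic stage (3 M HCl in MeOH, 45 °C, no stereochemical constraint) to give the racemic pentahydroxy compound F4. Treatment with NaN(SiMe3)2 and excess allyl chloroformate converts the four phenols, the tertiary alcohol and the C4 enol into the hexakis(allyl carbonate) F5. The Pd2(dba)3/(CF3)3-t-BuPHOX/Meldrum's acid conditions of step 9, with the appropriate enantiomer of the ligand, then remove every allyl carbonate and protonate the palladium enolate enantioselectively, arriving directly at 22 with no acid or base treatment after the stereocentre is set.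

## Further compounds

F1 | step 6 | 4-hydroxy-6-[2-oxo-4-(trimethylsilyl)but-3-yn-1-yl]-2H-pyran-2-one | C[Si](C)(C)C#CC(=O)Cc1cc(O)cc(=O)o1
F2 | step 6 | 5,7-dihydroxy-4H-chromen-4-one | O=c1ccoc2cc(O)cc(O)c12
F3 | step 9 | (3S,4S)-3-{3-[(2E)-7-hydroxy-3,7-dimethyloct-2-en-1-yl]-2,4-bis(methoxymethoxy)phenyl}-5,7-bis(methoxymethoxy)chroman-4-ol | C/C(=C\Cc1c(OCOC)ccc([C@H]2COc3cc(OCOC)cc(OCOC)c3[C@H]2O)c1OCOC)CCCC(C)(C)O
F4 | step 10 | racemic 3-{2,4-dihydroxy-3-[(2E)-7-hydroxy-3,7-dimethyloct-2-en-1-yl]phenyl}-5,7-dihydroxychroman-4-one | C/C(=C\Cc1c(O)ccc(C2COc3cc(O)cc(O)c3C2=O)c1O)CCCC(C)(C)O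
F5 | step 10 | allyl 3-{3-[(2E)-7-(allyloxycarbonyloxy)-3,7-dimethyloct-2-en-1-yl]-2,4-bis(allyloxycarbonyloxy)phenyl}-5,7-bis(allyloxycarbonyloxy)-2H-chromen-4-yl carbonate | C=CCOC(=O)OC1=C(c2ccc(OC(=O)OCC=C)c(C/C=C(\C)CCCC(C)(C)OC(=O)OCC=C)c2OC(=O)OCC=C)COc2cc(OC(=O)OCC=C)cc(OC(=O)OCC=C)c12
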